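Everything rests on opening ring B at two bonds that meet at C3: O4–C3 and C3–C2. C3 is flanked by the ring A oxygen O4 and by C2, which carries syringyl ring C and O1, so O4 can come from a phenol, C3 from a diazoacetate carbon and C2 from an aldehyde. One Rh2(OAc)4/chiral phosphoric acid operation should join 6-bromoeugenol, ethyl diazoacetate and O-tosylsyringaldehyde, making both bonds and both stereocentres of a syn aryloxy aldol. The precursors are a hindered 2-bromophenol with a spectator allyl group and an electron-poor, sulfonate-protected aldehyde. Ester-to-methyl reduction, palladium-catalysed O1–C8a closure, allyl isomerisation and detosylation then give the target.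

Key step: step 3

Remark on the chemistry: the syringyl oxygen is carried as a tosylate, not a silyl ether, because a para-sulfonyloxy group makes the aldehyde an electron-poor trap for the ylide, has no acidic hydrogen next to sulfur and should tolerate borohydrides, carbonate and palladium; the hand of the phosphoric acid that gives the (2S,3R) series is assumed to be fixed in a first screening run, both hands being available.

Step 1
Reactants: 1 eugenol (4-allyl-2-methoxyphenol)
Product: 2 4-allyl-2-bromo-6-methoxyphenol
Conditions: NBS (1.0 equiv), iPr2NH (10 mol%), CH2Cl2, 0 °C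
Reagents that add atoms: N-bromosuccinimide, O=C1CCC(=O)N1Br
Why: Electrophilic aromatic bromination (NBS with a secondary amine, ortho-selective for phenols) should take the only free position ortho to the hydroxyl, the para position being blocked by the allyl group, while the unactivated terminal alkene reacts far more slowly under these polar, non-radical conditions.

Step 2
Reactants: 3 syringaldehyde (4-hydroxy-3,5-dimethoxybenzaldehyde)
Product: 4 4-formyl-2,6-dimethoxyphenyl 4-methylbenzenesulfonate
Conditions: TsCl, Et3N, DMAP (cat.), CH2Cl2, 0 °C to rt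
Reagents that add atoms: p-toluenesulfonyl chloride, Cc1ccc(cc1)S(Cl)(=O)=O
Why: O-Sulfonylation of a phenol with a sulfonyl chloride and amine base is routine even between two methoxy groups, and the resulting aryl tosylate turns a donor oxygen into an acceptor substituent.

Step 3
Reactants: 2 4-allyl-2-bromo-6-methoxyphenol; 4 4-formyl-2,6-dimethoxyphenyl 4-methylbenzenesulfonate; 5 ethyl diazoacetate
Product: 7 ethyl (2S,3R)-2-(4-allyl-2-bromo-6-methoxyphenoxy)-3-hydroxy-3-[3,5-dimethoxy-4-(tosyloxy)phenyl]propanoate, via oxonium ylide 6 (not isolated)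
Conditions: Rh2(OAc)4 (2 mol%), (R)-TRIP [3,3'-bis(2,4,6-triisopropylphenyl)-1,1'-binaphthyl-2,2'-diyl hydrogen phosphate] (10 mol%), 4 Å MS, CH2Cl2, −20 °C; 5 (1.5 equiv) by syringe pump into 2 (1.0 equiv) and 4 (1.5 equiv)
Reagents that add atoms: none
Why: Proposed new method: Rh2(OAc)4 takes N2 out of 5 to give an electrophilic rhodium carbene, the phenol oxygen of 2 adds to it (O4–C3 bond) and the protic oxonium ylide 6, in effect a rhodium-associated enol, attacks the phosphoric-acid-bound aldehyde 4 through carbon (C3–C2 bond) before the 1,2-proton shift that would end in simple O–H insertion. The closest known reaction type is the Rh2(OAc)4/chiral phosphoric acid three-component coupling of aryldiazoacetates with alcohols and aldehydes or imines by ylide interception, which is stretched here to an acceptor-only diazo ester and a phenol. No ring is closed in this step. Both new stereocentres (S at the aryloxy carbon and R at the carbinol carbon, the future C3 and C2 of ring B) are to be set by the chiral phosphoric acid, which should bind the ylide O–H at its P=O oxygen and the aldehyde at its P–OH so that the enol carbon meets one aldehyde face in a closed, hydrogen-bonded array with the aryloxy and aryl groups apart (syn, threo). Interception has to beat proton transfer, which is why the aldehyde is made electron-poor by the para-sulfonyloxy group, used in excess and met by slowly added 5 at low temperature. Chemoselectivity for O–H attack over cyclopropanation of the allyl group should follow from the large excess of nucleophilic phenol over the fleeting carbene and from the unactivated, monosubstituted nature of that alkene.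

Step 4
Reactants: 7 ethyl (2S,3R)-2-(4-allyl-2-bromo-6-methoxyphenoxy)-3-hydroxy-3-[3,5-dimethoxy-4-(tosyloxy)phenyl]propanoate
Product: 8 (1R,2R)-2-(4-allyl-2-bromo-6-methoxyphenoxy)-1-[3,5-dimethoxy-4-(tosyloxy)phenyl]propane-1,3-diol
Conditions: LiBH4, THF, 0 °C to rt
Reagents that add atoms: none
Why: Borohydride reduction of an ester to a primary alcohol, fast here because the ester is activated by its α-aryloxy and β-hydroxy groups, should leave aryl bromide, aryl sulfonate and alkene alone and touch neither stereocentre (the descriptor at the aryloxy carbon becomes R by priority rules only).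

Step 5
Reactants: 8 (1R,2R)-2-(4-allyl-2-bromo-6-methoxyphenoxy)-1-[3,5-dimethoxy-4-(tosyloxy)phenyl]propane-1,3-diol
Product: 9 (2R,3R)-2-(4-allyl-2-bromo-6-methoxyphenoxy)-3-hydroxy-3-[3,5-dimethoxy-4-(tosyloxy)phenyl]propyl 4-methylbenzenesulfonate
Conditions: TsCl (1.1 equiv), pyridine, CH2Cl2, 0 °C
Reagents that add atoms: p-toluenesulfonyl chloride, Cc1ccc(cc1)S(Cl)(=O)=O
Why: Sulfonylation with TsCl in pyridine should pick the unhindered primary hydroxyl over the secondary benzylic one, which sits between an aryl ring and the carbon that carries the bulky aryloxy group.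

Step 6
Reactants: 9 (2R,3R)-2-(4-allyl-2-bromo-6-methoxyphenoxy)-3-hydroxy-3-[3,5-dimethoxy-4-(tosyloxy)phenyl]propyl 4-methylbenzenesulfonate
Product: 10 (1R,2R)-2-(4-allyl-2-bromo-6-methoxyphenoxy)-1-[3,5-dimethoxy-4-(tosyloxy)phenyl]propan-1-ol
Conditions: LiBHEt3 (2.5 equiv), THF, 0 °C to rt; aq NH4Cl
Reagents that add atoms: none
Why: Hydride SN2 displacement of a primary alkyl tosylate by LiBHEt3 gives the future C3 methyl group, whereas the aryl tosylate offers no carbon for substitution and neither stereocentre takes part.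

Step 7
Reactants: 10 (1R,2R)-2-(4-allyl-2-bromo-6-methoxyphenoxy)-1-[3,5-dimethoxy-4-(tosyloxy)phenyl]propan-1-ol
Product: 11 4-[(2R,3R)-7-allyl-5-methoxy-3-methyl-2,3-dihydro-1,4-benzodioxin-2-yl]-2,6-dimethoxyphenyl 4-methylbenzenesulfonate
Conditions: Pd(OAc)2 (5 mol%), rac-2-(di-tert-butylphosphino)-1,1'-binaphthyl (6 mol%), Cs2CO3, toluene, 70 °C
Reagents that add atoms: none
Why: Intramolecular palladium-catalysed aryl etherification (Buchwald–Hartwig C–O coupling, six-membered closure of ring B at O1–C8a) runs by oxidative addition of the aryl bromide to zerovalent palladium, alkoxide binding and reductive elimination driven by the bulky phosphine, so the C–O bond at C2 is never broken and the threo alcohol should give the trans (2R,3R) ring.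

Step 8
Reactants: 11 4-[(2R,3R)-7-allyl-5-methoxy-3-methyl-2,3-dihydro-1,4-benzodioxin-2-yl]-2,6-dimethoxyphenyl 4-methylbenzenesulfonate
Product: 12 4-[(2R,3R)-5-methoxy-3-methyl-7-[(E)-prop-1-enyl]-2,3-dihydro-1,4-benzodioxin-2-yl]-2,6-dimethoxyphenyl 4-methylbenzenesulfonate
Conditions: RuHCl(CO)(PPh3)3 (3 mol%), toluene, 80 °C
Reagents that add atoms: none
Why: Ruthenium hydride catalysed alkene isomerisation (hydride addition and β-hydride elimination) moves the terminal double bond into conjugation with ring A under thermodynamic control, which favours the (E)-propenyl isomer, and the neutral conditions should leave both stereocentres and the sulfonate untouched.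

Step 9
Reactants: 12 4-[(2R,3R)-5-methoxy-3-methyl-7-[(E)-prop-1-enyl]-2,3-dihydro-1,4-benzodioxin-2-yl]-2,6-dimethoxyphenyl 4-methylbenzenesulfonate
Product: 13 4-[(2R,3R)-5-methoxy-3-methyl-7-[(E)-prop-1-enyl]-2,3-dihydro-1,4-benzodioxin-2-yl]-2,6-dimethoxyphenol (CNP0227775.1)
Conditions: Mg turnings, MeOH, rt
Reagents that add atoms: none
Why: Dissolving-metal desulfonylation with Mg in MeOH cleaves the S–O bond of the aryl tosylate by electron transfer to the arenesulfonyl group at room temperature, where the electron-rich propenylarene and the benzylic ether bonds should not be reduced and the phenoxide is never heated with base, so C2 keeps its configuration.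

Compound list
1 | eugenol (4-allyl-2-methoxyphenol) | C=CCc1ccc(O)c(OC)c1 | starting material
2 | 4-allyl-2-bromo-6-methoxyphenol | C=CCc1cc(Br)c(O)c(OC)c1 | intermediate
3 | syringaldehyde (4-hydroxy-3,5-dimethoxybenzaldehyde) | COc1cc(C=O)cc(OC)c1O | starting material
4 | 4-formyl-2,6-dimethoxyphenyl 4-methylbenzenesulfonate | COc1cc(C=O)cc(OC)c1OS(=O)(=O)c1ccc(C)cc1 | intermediate
5 | ethyl diazoacetate | CCOC(=O)C=[N+]=[N-] | starting material
6 | protic oxonium ylide formed from 2 at the carbene carbon of 5 (not isolated) | C=CCc1cc(Br)c([OH+][CH-]C(=O)OCC)c(OC)c1 | intermediate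
7 | ethyl (2S,3R)-2-(4-allyl-2-bromo-6-methoxyphenoxy)-3-hydroxy-3-[3,5-dimethoxy-4-(tosyloxy)phenyl]propanoate | C=CCc1cc(Br)c(O[C@H](C(=O)OCC)[C@H](O)c2cc(OC)c(OS(=O)(=O)c3ccc(C)cc3)c(OC)c2)c(OC)c1 | intermediate
8 | (1R,2R)-2-(4-allyl-2-bromo-6-methoxyphenoxy)-1-[3,5-dimethoxy-4-(tosyloxy)phenyl]propane-1,3-diol | C=CCc1cc(Br)c(O[C@H](CO)[C@H](O)c2cc(OC)c(OS(=O)(=O)c3ccc(C)cc3)c(OC)c2)c(OC)c1 | intermediate
9 | (2R,3R)-2-(4-allyl-2-bromo-6-methoxyphenoxy)-3-hydroxy-3-[3,5-dimethoxy-4-(tosyloxy)phenyl]propyl 4-methylbenzenesulfonate | C=CCc1cc(Br)c(O[C@H](COS(=O)(=O)c2ccc(C)cc2)[C@H](O)c2cc(OC)c(OS(=O)(=O)c3ccc(C)cc3)c(OC)c2)c(OC)c1 | intermediate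
10 | (1R,2R)-2-(4-allyl-2-bromo-6-methoxyphenoxy)-1-[3,5-dimethoxy-4-(tosyloxy)phenyl]propan-1-ol | C=CCc1cc(Br)c(O[C@H](C)[C@H](O)c2cc(OC)c(OS(=O)(=O)c3ccc(C)cc3)c(OC)c2)c(OC)c1 | intermediate
11 | 4-[(2R,3R)-7-allyl-5-methoxy-3-methyl-2,3-dihydro-1,4-benzodioxin-2-yl]-2,6-dimethoxyphenyl 4-methylbenzenesulfonate | C=CCc1cc(OC)c2c(c1)O[C@H](c1cc(OC)c(OS(=O)(=O)c3ccc(C)cc3)c(OC)c1)[C@@H](C)O2 | intermediate
12 | 4-[(2R,3R)-5-methoxy-3-methyl-7-[(E)-prop-1-enyl]-2,3-dihydro-1,4-benzodioxin-2-yl]-2,6-dimethoxyphenyl 4-methylbenzenesulfonate | C/C=C/c1cc(OC)c2c(c1)O[C@H](c1cc(OC)c(OS(=O)(=O)c3ccc(C)cc3)c(OC)c1)[C@@H](C)O2 | intermediate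
13 | 4-[(2R,3R)-5-methoxy-3-methyl-7-[(E)-prop-1-enyl]-2,3-dihydro-1,4-benzodioxin-2-yl]-2,6-dimethoxyphenol | C/C=C/c1cc(OC)c2c(c1)O[C@H](c1cc(OC)c(O)c(OC)c1)[C@@H](C)O2 | target

Total step count: 9. Longest linear sequence: 8 steps (steps 1, 3, 4, 5, 6, 7, 8, 9, from eugenol; equally 2, 3–9 from syringaldehyde).

Steps most likely to fail

First, step 3 (proposed new method). Proton transfer within the oxonium ylide may outrun addition to the aldehyde and leave only O–H insertion. The carbene may also add to the allyl alkene, or the phosphoric acid may give weak facial control. The fallback uses known auxiliary chemistry; it sets out from 2 and comes back at 8, so step 4 is skipped.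
- Williamson alkylation of 2 with chloroacetic acid (NaOH, H2O, reflux) gives 2-(4-allyl-2-bromo-6-methoxyphenoxy)acetic acid F1.
- Its pivalic mixed anhydride (PivCl, Et3N, THF) acylates (S)-4-benzyl-2-oxazolidinone in the presence of LiCl to give (S)-4-benzyl-3-[2-(4-allyl-2-bromo-6-methoxyphenoxy)acetyl]oxazolidin-2-one F2.
- The (Z)-boron enolate (Bu2BOTf, iPr2NEt, CH2Cl2, −78 °C) adds to 4 through a Zimmerman–Traxler chair (Evans syn aldol) to give (S)-4-benzyl-3-[(2S,3R)-2-(4-allyl-2-bromo-6-methoxyphenoxy)-3-hydroxy-3-[3,5-dimethoxy-4-(tosyloxy)phenyl]propanoyl]oxazolidin-2-one F3.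
- LiBH4 (THF, MeOH, 0 °C) removes the auxiliary reductively and delivers diol 8.

Second, step 7. β-Hydride elimination from the palladium alkoxide (ketone formation with loss of bromine) or carbopalladation of the allyl group may compete with C–O reductive elimination. The fallback leaves palladium for a copper-mediated Ullmann etherification, in which the copper alkoxide has no ready β-hydride pathway and does not engage the alkene: 10 is heated with CuI, 3,4,7,8-tetramethyl-1,10-phenanthroline and Cs2CO3 in toluene at 110 °C. It sets out from 10 and comes back at 11, with retention at C2 as before, and passes through no new compound (F0).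

Third, step 9. Electron transfer from magnesium may spill over to the conjugated propenylarene and saturate or couple the side chain. The fallback changes the order so that the sulfonate is removed while the alkene is still isolated. It sets out from 11: Mg in MeOH at rt gives 4-[(2R,3R)-7-allyl-5-methoxy-3-methyl-2,3-dihydro-1,4-benzodioxin-2-yl]-2,6-dimethoxyphenol F4. Isomerisation of the free phenol with RuHCl(CO)(PPh3)3 in toluene at 80 °C then comes back to the route at 13.

Further compounds
F1 | step 3 | 2-(4-allyl-2-bromo-6-methoxyphenoxy)acetic acid | C=CCc1cc(Br)c(OCC(=O)O)c(OC)c1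
F2 | step 3 | (S)-4-benzyl-3-[2-(4-allyl-2-bromo-6-methoxyphenoxy)acetyl]oxazolidin-2-one | C=CCc1cc(Br)c(OCC(=O)N2C(=O)OC[C@@H]2Cc2ccccc2)c(OC)c1
F3 | step 3 | (S)-4-benzyl-3-[(2S,3R)-2-(4-allyl-2-bromo-6-methoxyphenoxy)-3-hydroxy-3-[3,5-dimethoxy-4-(tosyloxy)phenyl]propanoyl]oxazolidin-2-one | C=CCc1cc(Br)c(O[C@H](C(=O)N2C(=O)OC[C@@H]2Cc2ccccc2)[C@H](O)c2cc(OC)c(OS(=O)(=O)c3ccc(C)cc3)c(OC)c2)c(OC)c1
F0 | step 7 | none | none
F4 | step 9 | 4-[(2R,3R)-7-allyl-5-methoxy-3-methyl-2,3-dihydro-1,4-benzodioxin-2-yl]-2,6-dimethoxyphenol | C=CCc1cc(OC)c2c(c1)O[C@H](c1cc(OC)c(O)c(OC)c1)[C@@H](C)O2
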